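**Retrosynthetic overview**
1. The enal, the phenol and the CH2OH group are unmasked together at the end from a Weinreb amide, an aryl pivalate and an N-acyl oxazolidinone by one hydride reduction (step 5).
2. Key disconnection: the dioxane ring is cut at O4–C4a (aryl C–O bond) and at C2–C3, giving 3,4,5-trimethoxybenzaldehyde and a (2-bromoaryloxy)acetyl imide; forward, an Evans syn aldol and a palladium-catalysed aryl etherification by the aldol oxygen run in one flask (step 4).
3. Enabling feature: O1–C2(CH2OH)–C3(Ar)–O4 is a masked syn α-aryloxy-β-hydroxy acyl array (C2 is α to the carboxyl-level CH2OH carbon, C3 is a former aldehyde carbon whose oxygen becomes O4), and C4a lies ortho to the O1-bearing C8a of the benzo ring, so a bromine at C4a lets the aldol oxygen close the six-membered ring.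
4. The imide comes from 3-bromo-4,5-dihydroxybenzaldehyde through a 1,4-benzodioxin-2-one lactone that fixes the regiochemistry of the glycolate ether, activates the acyl group and hands over the phenol oxygen for protection.
5. Ring order: both benzene rings are bought; the temporary lactone ring is made in step 1 and opened in step 3; the dioxane ring, the only ring of the target that is built, is closed in step 4.

Key step: step 4

Remark: positions are numbered as in 2,3-dihydro-1,4-benzodioxine with O1 on the benzo carbon C8a next to the hydroxyl-bearing C8, C2 carrying the CH2OH (or acyl) carbon, C3 the trimethoxyphenyl group and O4 bonded to C4a; the boron enolate of the aryloxyacetyl imide is assumed to follow the usual Evans syn facial preference of alkoxyacetyl imides.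

Step 1
Reactants: 1 3-bromo-4,5-dihydroxybenzaldehyde; 2 methyl bromoacetate
Product: 4 8-bromo-3-oxo-2,3-dihydro-1,4-benzodioxine-6-carbaldehyde, via hydroxy ester 3 (not isolated)
Conditions: NaHCO3, NaI (cat.), DMF, 40 °C; aqueous work-up; then TsOH (cat.), toluene, reflux with removal of MeOH
Reagents that add atoms: none
Why: Williamson O-alkylation should take place at the more acidic phenol oxygen (para to the formyl group, ortho to bromine), and the neighbouring phenol then lactonises onto the methyl ester under acid catalysis (intramolecular transesterification) as methanol is removed.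

Step 2
Reactants: 4 8-bromo-3-oxo-2,3-dihydro-1,4-benzodioxine-6-carbaldehyde; 5 N-methoxy-N-methyl-2-(triphenylphosphoranylidene)acetamide
Product: 6 (2E)-3-(8-bromo-3-oxo-2,3-dihydro-1,4-benzodioxin-6-yl)-N-methoxy-N-methylprop-2-enamide
Conditions: CH2Cl2, 25 °C
Reagents that add atoms: none
Why: Wittig olefination of the aryl aldehyde with the amide-stabilised ylide should give the E-enamide selectively, while the less electrophilic aryl lactone should stay intact at room temperature.

Step 3
Reactants: 6 (2E)-3-(8-bromo-3-oxo-2,3-dihydro-1,4-benzodioxin-6-yl)-N-methoxy-N-methylprop-2-enamide; 7 (4R)-4-benzyl-1,3-oxazolidin-2-one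
Product: 9 2-{2-[(4R)-4-benzyl-2-oxo-1,3-oxazolidin-3-yl]-2-oxoethoxy}-3-bromo-5-[(1E)-3-[methoxy(methyl)amino]-3-oxoprop-1-en-1-yl]phenyl 2,2-dimethylpropanoate, via lithium phenolate 8 (not isolated)
Conditions: 7 (1.1 equiv), n-BuLi (1.05 equiv), THF, −78 °C; add 6, −78 to 0 °C; then PivCl, 0 to 25 °C
Reagents that add atoms: pivaloyl chloride CC(C)(C)C(=O)Cl
Why: N-acylation of the lithiated oxazolidinone by the activated aryl ester (the lactone) opens the ring, driven by release of the much less basic phenoxide 8, which is capped in the same flask by O-acylation with pivaloyl chloride before it can re-lactonise.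

Step 4
Reactants: 9 2-{2-[(4R)-4-benzyl-2-oxo-1,3-oxazolidin-3-yl]-2-oxoethoxy}-3-bromo-5-[(1E)-3-[methoxy(methyl)amino]-3-oxoprop-1-en-1-yl]phenyl 2,2-dimethylpropanoate; 10 3,4,5-trimethoxybenzaldehyde
Product: 14 (4R)-4-benzyl-3-{[(2R,3S)-8-[(2,2-dimethylpropanoyl)oxy]-6-[(1E)-3-[methoxy(methyl)amino]-3-oxoprop-1-en-1-yl]-3-(3,4,5-trimethoxyphenyl)-2,3-dihydro-1,4-benzodioxin-2-yl]carbonyl}-1,3-oxazolidin-2-one, via boron enolate 11 (not isolated), via boron aldolate 12 (not isolated), via aldol adduct 13 (not isolated)
Conditions: Bu2BOTf (1.5 equiv), iPr2NEt (1.8 equiv), CH2Cl2, −78 to 0 °C; 10, −78 to 0 °C; MeOH, evaporate to dryness (twice, toluene chase); then Pd(OAc)2 (5 mol %), 2-(di-tert-butylphosphino)-1,1'-binaphthyl (6 mol %), Cs2CO3, toluene, 65 °C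
Reagents that add atoms: none
Why: Soft enolisation of the imide with Bu2BOTf and iPr2NEt should give the Z-boron enolate 11, which adds to aldehyde 10 through a closed chair transition state (Evans syn aldol, Zimmerman–Traxler model) and so forms the C2–C3 bond. The (R)-benzyl group of the auxiliary, held with its carbonyl dipole opposed to the enolate oxygen, screens one enolate face, so aldolate 12 should have the 2R,3S configuration, with C2 set by the enolate face and C3 by the chair with the aryl group equatorial. Methanolysis removes boron as Bu2BOMe and frees alcohol 13, whose oxygen is the former aldehyde oxygen; zerovalent palladium then inserts into the C–Br bond ortho to the ether oxygen, Cs2CO3 deprotonates the hydroxyl on divalent palladium to a seven-membered aryl(alkoxo)palladium chelate, and C–O reductive elimination closes the six-membered dioxane ring (closest known reaction: Buchwald–Hartwig intramolecular aryl etherification of secondary alcohols). This ring closure is an intramolecular O-arylation that touches neither stereocentre, so the syn aldol pair is carried with retention into the trans 2,3-disubstituted ring. The step needs reductive elimination to outrun β-hydride elimination, retro-aldol cleavage and attack of the alkoxide on the oxazolidinone, which the bulky electron-rich biaryl phosphine, the weak insoluble base in toluene and the intramolecular delivery of the hydroxyl should secure; the ring size is fixed because only the brominated carbon next to the aryloxy oxygen can be reached and the carboxyl-level C2 substituent offers no second hydroxyl.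

Step 5
Reactants: 14 (4R)-4-benzyl-3-{[(2R,3S)-8-[(2,2-dimethylpropanoyl)oxy]-6-[(1E)-3-[methoxy(methyl)amino]-3-oxoprop-1-en-1-yl]-3-(3,4,5-trimethoxyphenyl)-2,3-dihydro-1,4-benzodioxin-2-yl]carbonyl}-1,3-oxazolidin-2-one
Product: 15 (2E)-3-[(2S,3S)-8-hydroxy-2-(hydroxymethyl)-3-(3,4,5-trimethoxyphenyl)-2,3-dihydro-1,4-benzodioxin-6-yl]prop-2-enal
Conditions: LiAlH4 (3 equiv), THF, −40 to 0 °C; then aq. KNaC4H4O6
Reagents that add atoms: none
Why: LiAlH4 should reduce the N-acyl oxazolidinone through the aldehyde to the primary alcohol and cleave the aryl pivalate, whereas the Weinreb amide is held as the stable five-membered aluminium chelate of its hemiaminal and releases the E-enal only on aqueous work-up (Weinreb amide reduction); no stereocentre is touched, and C2 changes its descriptor from R to S only through the priority change.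

**Compound list**
1 | 3-bromo-4,5-dihydroxybenzaldehyde | O=Cc1cc(O)c(O)c(Br)c1 | starting material
2 | methyl bromoacetate | COC(=O)CBr | starting material
3 | methyl 2-(2-bromo-4-formyl-6-hydroxyphenoxy)acetate | COC(=O)COc1c(O)cc(C=O)cc1Br | intermediate
4 | 8-bromo-3-oxo-2,3-dihydro-1,4-benzodioxine-6-carbaldehyde | O=Cc1cc(Br)c2OCC(=O)Oc2c1 | intermediate
5 | N-methoxy-N-methyl-2-(triphenylphosphoranylidene)acetamide | CON(C)C(=O)C=P(c1ccccc1)(c1ccccc1)c1ccccc1 | starting material
6 | (2E)-3-(8-bromo-3-oxo-2,3-dihydro-1,4-benzodioxin-6-yl)-N-methoxy-N-methylprop-2-enamide | CON(C)C(=O)/C=C/c1cc(Br)c2OCC(=O)Oc2c1 | intermediate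
7 | (4R)-4-benzyl-1,3-oxazolidin-2-one | O=C1N[C@H](Cc2ccccc2)CO1 | starting material
8 | lithium 2-{2-[(4R)-4-benzyl-2-oxo-1,3-oxazolidin-3-yl]-2-oxoethoxy}-3-bromo-5-[(1E)-3-[methoxy(methyl)amino]-3-oxoprop-1-en-1-yl]phenolate | [Li+].CON(C)C(=O)/C=C/c1cc([O-])c(OCC(=O)N2[C@H](Cc3ccccc3)COC2=O)c(Br)c1 | intermediate
9 | 2-{2-[(4R)-4-benzyl-2-oxo-1,3-oxazolidin-3-yl]-2-oxoethoxy}-3-bromo-5-[(1E)-3-[methoxy(methyl)amino]-3-oxoprop-1-en-1-yl]phenyl 2,2-dimethylpropanoate | CON(C)C(=O)/C=C/c1cc(OC(=O)C(C)(C)C)c(OCC(=O)N2[C@H](Cc3ccccc3)COC2=O)c(Br)c1 | intermediate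
10 | 3,4,5-trimethoxybenzaldehyde | COc1cc(C=O)cc(OC)c1OC | starting material
11 | (Z)-O-dibutylboryl enolate of imide 9 (aryloxy group cis to the boron-bearing oxygen) | CCCCB(CCCC)O/C(=C\Oc1c(Br)cc(/C=C/C(=O)N(C)OC)cc1OC(=O)C(C)(C)C)N1[C@H](Cc2ccccc2)COC1=O | intermediate
12 | O-dibutylboryl ether of the (2R,3S) aldol adduct 13 | COc1cc([C@H](OB(CCCC)CCCC)[C@@H](Oc2c(Br)cc(/C=C/C(=O)N(C)OC)cc2OC(=O)C(C)(C)C)C(=O)N2[C@H](Cc3ccccc3)COC2=O)cc(OC)c1OC | intermediate
13 | 2-{[(2R,3S)-1-[(4R)-4-benzyl-2-oxo-1,3-oxazolidin-3-yl]-3-hydroxy-1-oxo-3-(3,4,5-trimethoxyphenyl)propan-2-yl]oxy}-3-bromo-5-[(1E)-3-[methoxy(methyl)amino]-3-oxoprop-1-en-1-yl]phenyl 2,2-dimethylpropanoate | COc1cc([C@H](O)[C@@H](Oc2c(Br)cc(/C=C/C(=O)N(C)OC)cc2OC(=O)C(C)(C)C)C(=O)N2[C@H](Cc3ccccc3)COC2=O)cc(OC)c1OC | intermediate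
14 | (4R)-4-benzyl-3-{[(2R,3S)-8-[(2,2-dimethylpropanoyl)oxy]-6-[(1E)-3-[methoxy(methyl)amino]-3-oxoprop-1-en-1-yl]-3-(3,4,5-trimethoxyphenyl)-2,3-dihydro-1,4-benzodioxin-2-yl]carbonyl}-1,3-oxazolidin-2-one | COc1cc([C@@H]2Oc3cc(/C=C/C(=O)N(C)OC)cc(OC(=O)C(C)(C)C)c3O[C@H]2C(=O)N2[C@H](Cc3ccccc3)COC2=O)cc(OC)c1OC | intermediate
15 | (2E)-3-[(2S,3S)-8-hydroxy-2-(hydroxymethyl)-3-(3,4,5-trimethoxyphenyl)-2,3-dihydro-1,4-benzodioxin-6-yl]prop-2-enal | COc1cc([C@@H]2Oc3cc(/C=C/C=O)cc(O)c3O[C@H]2CO)cc(OC)c1OC | target

**Step count and risks**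
Total step count: 5. Longest linear sequence: 5 steps (from 1).

Steps most likely to fail:

Step 4. Under the basic coupling conditions the β-alkoxide of the imide aldol may fragment by retro-aldol cleavage or attack the oxazolidinone carbonyl. The palladium alkoxide may undergo β-hydride elimination with loss of the bromine. Boron triflate held by the Weinreb amide may also erode the syn selectivity of the aldol. The fallback sets out from 9 and 10: the aldol is run alone with the same methanol work-up and 13 is isolated. Yb(OTf)3-catalysed methanolysis then exchanges the auxiliary for a methyl ester to give the methyl ester aldol F1, which has no imide left to cleave. A copper-catalysed Ullmann etherification (CuI, 3,4,7,8-tetramethyl-1,10-phenanthroline, Cs2CO3, toluene, 90 °C), which cannot lose the bromine by β-hydride elimination, should close the ring to the methyl benzodioxine-2-carboxylate F2. LiAlH4 under the conditions of step 5 then reduces the ester, the pivalate and the Weinreb amide, and the fallback comes back to the route at 15.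

Step 5. Chemoselectivity among the three hydride acceptors may be lost: the chelated Weinreb adduct may be over-reduced to the allylic alcohol, the enamide may suffer conjugate reduction, or the imide adduct may not collapse fully. The fallback sets out from 14 and uses two selective reagents instead of one. NaBH4 in THF/H2O (0 to 25 °C) removes the auxiliary reductively and should give the hydroxymethyl Weinreb amide F3; any pivalate lost at this stage is harmless. iBu2AlH (DIBAL-H, CH2Cl2, −78 °C) then cleaves the pivalate and stops the Weinreb amide at the aldehyde level, and the fallback comes back to the route at 15.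

Step 1. O-alkylation may occur at the other phenol oxygen or at both, which would carry a regioisomeric lactone forward. The fallback sets out from 2, which O-alkylates the single phenol of purchased 5-bromovanillin F4 (K2CO3, DMF) to give methyl 2-(2-bromo-4-formyl-6-methoxyphenoxy)acetate F5 with unambiguous regiochemistry. BBr3 (CH2Cl2, −78 to 0 °C) should then cleave the aryl methyl ether to 3 (or its acid), and the acid-catalysed lactonisation of step 1 brings the fallback back to the route at 4.

**Further compounds**
F1 | step 4 | methyl (2R,3S)-2-{2-bromo-6-[(2,2-dimethylpropanoyl)oxy]-4-[(1E)-3-[methoxy(methyl)amino]-3-oxoprop-1-en-1-yl]phenoxy}-3-hydroxy-3-(3,4,5-trimethoxyphenyl)propanoate | COc1cc([C@H](O)[C@@H](Oc2c(Br)cc(/C=C/C(=O)N(C)OC)cc2OC(=O)C(C)(C)C)C(=O)OC)cc(OC)c1OC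
F2 | step 4 | methyl (2R,3S)-8-[(2,2-dimethylpropanoyl)oxy]-6-[(1E)-3-[methoxy(methyl)amino]-3-oxoprop-1-en-1-yl]-3-(3,4,5-trimethoxyphenyl)-2,3-dihydro-1,4-benzodioxine-2-carboxylate | COc1cc([C@@H]2Oc3cc(/C=C/C(=O)N(C)OC)cc(OC(=O)C(C)(C)C)c3O[C@H]2C(=O)OC)cc(OC)c1OC
F3 | step 5 | (2E)-3-{(2S,3S)-8-[(2,2-dimethylpropanoyl)oxy]-2-(hydroxymethyl)-3-(3,4,5-trimethoxyphenyl)-2,3-dihydro-1,4-benzodioxin-6-yl}-N-methoxy-N-methylprop-2-enamide | COc1cc([C@@H]2Oc3cc(/C=C/C(=O)N(C)OC)cc(OC(=O)C(C)(C)C)c3O[C@H]2CO)cc(OC)c1OC
F4 | step 1 | 3-bromo-4-hydroxy-5-methoxybenzaldehyde (5-bromovanillin) | COc1cc(C=O)cc(Br)c1O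
F5 | step 1 | methyl 2-(2-bromo-4-formyl-6-methoxyphenoxy)acetate | COC(=O)COc1c(OC)cc(C=O)cc1Br
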